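Two chemists disagree about three flasks. In each, solid substrate dissolves to starting material, which opens to the open intermediate. That intermediate goes reversibly to the target and to the isomer of the product, and the capture agent traps a little of it.

| flask | solid substrate | capture agent | temperature | time |
|---|---|---|---|---|
| theta | 1.0 M | 0.100 M | 110 °C | 12 min |
| gamma | 1.0 M | 0.100 M | 85 °C | 12 min |
| alpha | 1.0 M | 0.100 M | 60 °C | 12 min |

    starting material → open intermediate (k1 = 0.0053 s⁻¹, Ea1 = 118 kJ mol⁻¹)
    open intermediate ⇌ target (K2 = 1.4, k2 = 0.0043 s⁻¹, Ea2 = 107 kJ mol⁻¹, ΔH2 = −20.0 kJ mol⁻¹)
    open intermediate ⇌ isomer of the product (K3 = 2.1, k3 = 1.3 × 10⁻⁴ s⁻¹, Ea3 = 123 kJ mol⁻¹, ΔH3 = 40.0 kJ mol⁻¹)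
    solid substrate ⇌ starting material, rate k4*(cs4 - [starting material]) while solid is left; crystals form when [starting material] > cs4 (cs4 = 0.81 M, k4 = 0.0057 s⁻¹)
    open intermediate + capture agent → trapped intermediate (k5 = 0.0016 M⁻¹ s⁻¹, Ea5 = 68.0 kJ mol⁻¹)
    (constants at 110 °C)

- as a solid, counted per litre of solution: solid substrate
- the list of constants is for 110 °C, to be carried to other temperatures by the activation energies and enthalpies
- at the start none of the solid substrate is in solution
- what has only dissolved of solid substrate counts as not reacted

1. which flask leads in amount of target, in percent of the solid substrate charged ("all alike" within 1.5 percentage points) (theta / gamma / alpha / all alike)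
2. how much target is there at the end, in percent of the solid substrate charged: theta
3. how much target is there at the end, in percent of the solid substrate charged: gamma
4. how much target is there at the end, in percent of the solid substrate charged: alpha

The first chemist argues from equilibrium. In theta the relaxation half-life between open intermediate and target is 1.57 min, short against the 12 min of the run, so [target]/[open intermediate] should stand at 1.4, a share of 58.3%. The step is exothermic, so in alpha the constant is 3.59, a share of 78.2%, and the coldest flask should lead: this is thermodynamic control.

I take the second side, kinetic control, and reckon in powers of ten. That half-life belongs to theta, and the opening step must come first. In alpha the opening constant falls by the factor 260 to 2.04 × 10⁻⁵ s⁻¹, and scaling that factor's logarithm by the activation energies brings the forward constant to target to 2.78 × 10⁻⁵ s⁻¹. Dissolution has the time constant 175 s. Together these give 9.29 × 10⁻⁵, or −4.03 as a power of ten. This is my series number: the two forward constants multiplied together and by the double time integral of the dissolution curve. It is the fraction of saturated [starting material] that has reached the target by the start-up law, which holds while the number is far below one.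

So alpha should hold 0.00753% of the charge as target. The same number for theta is 3.73, which is 4.60 powers of ten higher. It stands above one, so the start-up law does not hold for theta, and I put theta first without a figure of my own. I leave gamma unreckoned.

The forecast also names theta: 46% (41% to 50%) for theta, 1.8% (1.4% to 2.3%) for gamma and 0.007% (0.005% to 0.01%) for alpha, since “the high activation energies of the two sequential steps slow them so much”.

The simulation puts theta first, with 46.7% in theta, 1.84% in gamma and 0.00742% in alpha.

The series number of alpha gave 0.00753% against that 0.00742%, and for the alpha flask left 120 min it gives 1.14% against 1.03%. The first chemist's ratio appears in the theta flask read at 20 min, where the series number is 12.3 and [target]/[open intermediate] reads 1.40 beside the constant 1.4. At 120 min the colder gamma flask holds 53.7% of target, more than the 39.0% in theta.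

The numbers of this flask belong to no real substance; what happens was integrated by code.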